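The only C=C bond of the six-membered carbocycle, C1=C2, lies between the two carbonyl carbons C6 and C3 (ring C1(C13H2OAc)=C2H–C3(=O)–C4–C5–C6(=O); chain C7–C12 on C4), and everything rests on disconnecting the ring there. With C3 and C6 kept as carbinols, ring-closing metathesis of the C3 vinyl group with the C1 methylene group closes the ring and forms the trisubstituted alkene in one operation, which removes any need to epoxidise a quinone. The precursor is an acyclic cis-epoxide carrying the finished threo C4/C5/C7 stereotriad, both acetates, a C3 silyl ether, a free C6 hydroxyl and C12 as a silyl-protected alcohol. One late oxidation then gives the enedione and the dienal together.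

Key step: step 17

Remark: atoms are numbered as in the paragraph above (C13 is the acetoxymethyl carbon). The carbinol centres C3 and C6 are made without control and carried as epimer mixtures (left undefined in the SMILES), since both end as ketones.

Step 1
Reactants: 1 (E)-pent-2-en-4-yn-1-ol
Product: 3 (2E,4E)-5-iodo-4-methylpenta-2,4-dien-1-ol, via alkenylalane 2 (not isolated)
Conditions: AlMe3 (3 equiv), Cp2ZrCl2 (0.25 equiv), CH2Cl2, 0 °C to rt; then I2, THF, −30 to 0 °C
Reagents that add atoms: trimethylaluminium, C[Al](C)C; iodine, II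
Why: Zirconium-catalysed Negishi carboalumination adds methyl and aluminium syn across the terminal alkyne with the metal on the terminal carbon (the hydroxyl rides as its aluminium alkoxide), and iodinolysis with retention gives the (E)-iodoalkene.

Step 2
Reactants: 3 (2E,4E)-5-iodo-4-methylpenta-2,4-dien-1-ol
Product: 4 tert-butyl{[(2E,4E)-5-iodo-4-methylpenta-2,4-dien-1-yl]oxy}diphenylsilane
Conditions: TBDPSCl, imidazole, CH2Cl2, 0 °C to rt
Reagents that add atoms: tert-butyl(chloro)diphenylsilane, CC(C)(C)[Si](Cl)(c1ccccc1)c1ccccc1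
Why: Routine silylation of a primary allylic alcohol; the robust TBDPS ether is meant to survive every later step until the final fluoride treatment.

Step 3
Reactants: 4 tert-butyl{[(2E,4E)-5-iodo-4-methylpenta-2,4-dien-1-yl]oxy}diphenylsilane
Product: 6 (2E,4E)-6-[(tert-butyldiphenylsilyl)oxy]-3-methylhexa-2,4-dienal, via dienyllithium 5 (not isolated)
Conditions: t-BuLi (2.1 equiv), Et2O, −78 °C; then DMF, −78 to 0 °C; aq. NH4Cl
Reagents that add atoms: N,N-dimethylformamide, CN(C)C=O
Why: Iodine–lithium exchange proceeds with retention of alkene geometry, and Bouveault-type formylation of the alkenyllithium with DMF installs C7 as the aldehyde.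

Step 4
Reactants: 7 but-2-yne-1,4-diol
Product: 8 (E)-2-(tributylstannyl)but-2-ene-1,4-diol
Conditions: Bu3SnH, PdCl2(PPh3)2 (2 mol %), THF, rt
Reagents that add atoms: tributylstannane, CCCC[SnH](CCCC)CCCC
Why: Palladium-catalysed hydrostannation adds H and SnBu3 syn to the symmetrical alkyne, so there is no regiochemical issue and the two hydroxymethyl arms (C3 and C6) end up cis, as the later ring requires.

Step 5
Reactants: 8 (E)-2-(tributylstannyl)but-2-ene-1,4-diol
Product: 9 tributyl(2,2-dimethyl-4,7-dihydro-1,3-dioxepin-5-yl)stannane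
Conditions: Me2C(OMe)2, PPTS (cat.), CH2Cl2, rt
Reagents that add atoms: 2,2-dimethoxypropane, COC(C)(C)OC
Why: Acid-catalysed transacetalisation of the cis-1,4-diol gives the seven-membered acetonide, which masks both arms in one step and tolerates the alkyllithium used next.

Step 6
Reactants: 9 tributyl(2,2-dimethyl-4,7-dihydro-1,3-dioxepin-5-yl)stannane; 6 (2E,4E)-6-[(tert-butyldiphenylsilyl)oxy]-3-methylhexa-2,4-dienal
Product: 11 rac-(2E,4E)-6-[(tert-butyldiphenylsilyl)oxy]-1-(2,2-dimethyl-4,7-dihydro-1,3-dioxepin-5-yl)-3-methylhexa-2,4-dien-1-ol, via alkenyllithium 10 (not isolated)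
Conditions: n-BuLi, THF, −78 °C; then 6, −78 °C; aq. NH4Cl
Reagents that add atoms: none
Why: Tin–lithium exchange gives the C4 alkenyllithium, whose 1,2-addition to the enal carbonyl forms the C4–C7 bond; the bis-allylic alcohol is racemic at C7.

Step 7
Reactants: 11 racemic bis-allylic alcohol
Product: 12 erythro epoxy alcohol, (4R,5R,7R) in the numbering above
Conditions: Ti(OiPr)4 (1.0 equiv), D-(−)-diisopropyl tartrate (1.2 equiv), t-BuOOH (0.6 equiv), 4 Å MS, CH2Cl2, −20 °C
Reagents that add atoms: tert-butyl hydroperoxide, CC(C)(C)OO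
Why: Sharpless asymmetric epoxidation run as a kinetic resolution: with D-(−)-tartrate the (7R)-alcohol is matched for oxygen delivery to C4=C5 and should give the erythro epoxy alcohol with the required epoxide configuration, whereas the (7S)-alcohol is mismatched there and matched only at its other allylic alkene C8=C9, so it is left behind or diverted to a separable isomer and cannot erode the enantiopurity of 12.

Step 8
Reactants: 12 erythro epoxy alcohol
Product: 13 threo epoxy acetate, (4R,5R,7S)
Conditions: PPh3, DIAD, AcOH, toluene, 0 °C to rt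
Reagents that add atoms: acetic acid, CC(=O)O
Why: Mitsunobu esterification displaces the activated C7 oxygen by SN2 with inversion, turning the erythro alcohol into the threo (7S)-acetate of the target; the oxygen-bearing C4 disfavours ionisation and so limits allylic scrambling.

Step 9
Reactants: 13 threo epoxy acetate
Product: 14 epoxy diol (C3 and C6 hydroxymethyl groups free)
Conditions: PPTS (0.2 equiv), MeOH, 0 °C to rt
Reagents that add atoms: none
Why: Mild acid-catalysed transacetalisation to methanol removes the labile seven-membered acetonide while the acetate, the electron-poor epoxide and the TBDPS ether should be untouched.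

Step 10
Reactants: 14 epoxy diol
Product: 15 C6 mono(triethylsilyl) ether
Conditions: TESCl (1.05 equiv), imidazole, CH2Cl2, −78 to −40 °C
Reagents that add atoms: chlorotriethylsilane, CC[Si](Cl)(CC)CC
Why: Kinetic monosilylation: the C6 hydroxymethyl group on the epoxide CH is far more accessible than the neopentyl-type C3 hydroxymethyl group on the fully substituted C4, so one equivalent of chlorosilane at low temperature should react at C6–OH.

Step 11
Reactants: 15 C6 mono(triethylsilyl) ether
Product: 16 C3 aldehyde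
Conditions: DMP, NaHCO3, CH2Cl2, 0 °C to rt
Reagents that add atoms: none
Why: Dess–Martin oxidation of the remaining primary alcohol gives an aldehyde with no alpha-hydrogen, which therefore cannot epimerise or eliminate.

Step 12
Reactants: 16 C3 aldehyde; 17 vinylmagnesium bromide
Product: 18 C3 vinyl carbinol (epimers at C3)
Conditions: THF, −78 °C; quench at −78 °C with aq. NH4Cl
Reagents that add atoms: none
Why: Grignard 1,2-addition to the aldehyde at −78 °C is much faster than attack on the hindered secondary acetate; the new C3 centre forms without control, which is immaterial because C3 becomes a ketone.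

Step 13
Reactants: 18 C3 vinyl carbinol
Product: 19 C3,C6-bis(triethylsilyl) ether
Conditions: TESOTf, 2,6-lutidine, CH2Cl2, −78 °C
Reagents that add atoms: triethylsilyl trifluoromethanesulfonate, CC[Si](CC)(CC)OS(=O)(=O)C(F)(F)F
Why: Low-temperature silylation with the silyl triflate caps the hindered secondary allylic alcohol before it can accept the neighbouring C7 acetyl group, and shields it from the next oxidation.

Step 14
Reactants: 19 C3,C6-bis(triethylsilyl) ether
Product: 20 C6 aldehyde
Conditions: (COCl)2, DMSO, CH2Cl2, −78 to −30 °C; then Et3N, −78 to 0 °C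
Reagents that add atoms: none
Why: Under Swern conditions a primary triethylsilyl ether is cleaved by the chlorosulfonium reagent and oxidised in the same flask, whereas secondary TES ethers and the TBDPS ether are inert; this known selective direct oxidation saves a separate deprotection.

Step 15
Reactants: 20 C6 aldehyde; 21 2-bromoprop-2-en-1-ol
Product: 22 C6,C13 diol (epimers at C3 and C6)
Conditions: CrCl2 (6 equiv), NiCl2 (2 mol %), DMF, rt
Reagents that add atoms: none
Why: Nozaki–Hiyama–Kishi coupling: the nickel-activated alkenyl bromide is passed to chromium and adds only to the aldehyde, tolerating the acetate, the epoxide and the free hydroxyl; the C6 centre forms without control and is later oxidised.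

Step 16
Reactants: 22 C6,C13 diol
Product: 23 acyclic epoxy diene, the metathesis precursor (C13 acetate, C6–OH free)
Conditions: AcCl (1.1 equiv), 2,4,6-collidine, CH2Cl2, −78 °C
Reagents that add atoms: acetyl chloride, CC(Cl)=O
Why: Acetyl chloride with collidine at −78 °C acylates primary alcohols selectively, so only the C13 hydroxyl should be acetylated and the secondary C6 hydroxyl stays free for the ring closure.

Step 17
Reactants: 23 acyclic epoxy diene
Product: 24 cyclohexene (C3–OTES, C6–OH, epoxide, both acetates, C12–OTBDPS)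
Conditions: second-generation Grubbs catalyst, RuCl2(=CHPh)(H2IMes)(PCy3) (10 mol %), CH2Cl2 (2 mM), 40 °C
Reagents that add atoms: none
Why: Ring-closing olefin metathesis: the ruthenium benzylidene exchanges onto the unhindered C2 vinyl group, the new alkylidene adds to the C1 methylene group in a [2+2] step, and the ruthenacyclobutane cycloreverts to the C1=C2 bond and Ru=CH2, which leaves as ethylene. The closest known reaction type is the metathesis of oxygenated octa-1,7-dienes, including ones with a 1,1-disubstituted alkene, to polyoxygenated cyclohexenes. The six-membered carbocycle C1–C6 is closed by alkene–alkene metathesis of two arms that the cis-epoxide holds on the same side of C4–C5, so the reacting termini are already near. No stereocentre is formed or touched. The step needs chemoselectivity for the C1 methylene over the chain alkenes: closure onto C10=C11 would need a trans-cycloheptene, but closure onto C8 would give an unstrained cyclopentene with loss of the chain and must be outrun, for which the allylic C6 hydroxyl is left free (hydroxyl-assisted capture of the 1,1-disubstituted alkene, releasing the favourable Ru=CH2) while C8=C9 is trisubstituted, flanked by the acetoxy-bearing C7 and the quaternary C4, and could only release a disubstituted alkylidene.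

Step 18
Reactants: 24 cyclohexene
Product: 25 triol diacetate (C3–OH, C6–OH, C12–OH)
Conditions: HF·pyridine, pyridine, THF, 0 °C to rt
Reagents that add atoms: none
Why: Buffered HF·pyridine cleaves the secondary TES ether and the primary TBDPS ether in one operation under mildly acidic conditions that should spare the acetates and the epoxide and not promote acyl migration.

Step 19
Reactants: 25 triol diacetate
Product: 26 target, (4R,5S,7S)
Conditions: DMP (4 equiv), NaHCO3, CH2Cl2, 0 °C to rt
Reagents that add atoms: none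
Why: Dess–Martin periodinane oxidises the two secondary allylic alcohols to the ene-1,4-dione and the primary dienylic alcohol to the dienal in one buffered, neutral operation, so the sensitive epoxy-enedione is formed last and meets neither acid nor base.

Compound list
1 | (E)-pent-2-en-4-yn-1-ol | C#C/C=C/CO | starting material
2 | dimethyl[(1E,3E)-5-(dimethylalumanyloxy)-2-methylpenta-1,3-dien-1-yl]alumane | C[Al](C)OC/C=C/C(C)=C/[Al](C)C | intermediate
3 | (2E,4E)-5-iodo-4-methylpenta-2,4-dien-1-ol | OC/C=C/C(C)=C/I | intermediate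
4 | tert-butyl{[(2E,4E)-5-iodo-4-methylpenta-2,4-dien-1-yl]oxy}diphenylsilane | CC(C)(C)[Si](OC/C=C/C(C)=C/I)(c1ccccc1)c1ccccc1 | intermediate
5 | [(1E,3E)-5-(tert-butyldiphenylsilyloxy)-2-methylpenta-1,3-dien-1-yl]lithium | [Li]/C=C(C)/C=C/CO[Si](C(C)(C)C)(c1ccccc1)c1ccccc1 | intermediate
6 | (2E,4E)-6-[(tert-butyldiphenylsilyl)oxy]-3-methylhexa-2,4-dienal | O=C/C=C(C)/C=C/CO[Si](C(C)(C)C)(c1ccccc1)c1ccccc1 | intermediate
7 | but-2-yne-1,4-diol | OCC#CCO | starting material
8 | (E)-2-(tributylstannyl)but-2-ene-1,4-diol | OC/C=C(/[Sn](CCCC)(CCCC)CCCC)CO | intermediate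
9 | tributyl(2,2-dimethyl-4,7-dihydro-1,3-dioxepin-5-yl)stannane | CC1(C)OCC=C(CO1)[Sn](CCCC)(CCCC)CCCC | intermediate
10 | (2,2-dimethyl-4,7-dihydro-1,3-dioxepin-5-yl)lithium | [Li]C1=CCOC(C)(C)OC1 | intermediate
11 | rac-(2E,4E)-6-[(tert-butyldiphenylsilyl)oxy]-1-(2,2-dimethyl-4,7-dihydro-1,3-dioxepin-5-yl)-3-methylhexa-2,4-dien-1-ol | CC1(C)OCC=C(CO1)C(O)/C=C(C)/C=C/CO[Si](C(C)(C)C)(c2ccccc2)c2ccccc2 | intermediate
12 | (1R,2E,4E)-6-[(tert-butyldiphenylsilyl)oxy]-1-[(1R,7R)-4,4-dimethyl-3,5,8-trioxabicyclo[5.1.0]octan-1-yl]-3-methylhexa-2,4-dien-1-ol (erythro; 4R,5R,7R) | CC1(C)OC[C@]2([C@@H](/C=C(C)/C=C/CO[Si](C(C)(C)C)(c3ccccc3)c3ccccc3)O)O[C@@H]2CO1 | intermediate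
13 | (1S,2E,4E)-6-[(tert-butyldiphenylsilyl)oxy]-1-[(1R,7R)-4,4-dimethyl-3,5,8-trioxabicyclo[5.1.0]octan-1-yl]-3-methylhexa-2,4-dien-1-yl acetate (threo; 4R,5R,7S) | CC1(C)OC[C@]2([C@H](/C=C(C)/C=C/CO[Si](C(C)(C)C)(c3ccccc3)c3ccccc3)OC(C)=O)O[C@@H]2CO1 | intermediate
14 | (1S,2E,4E)-1-[(2R,3R)-2,3-bis(hydroxymethyl)oxiran-2-yl]-6-[(tert-butyldiphenylsilyl)oxy]-3-methylhexa-2,4-dien-1-yl acetate | OC[C@]1([C@H](/C=C(C)/C=C/CO[Si](C(C)(C)C)(c2ccccc2)c2ccccc2)OC(C)=O)O[C@@H]1CO | intermediate
15 | (1S,2E,4E)-6-[(tert-butyldiphenylsilyl)oxy]-1-[(2R,3R)-2-(hydroxymethyl)-3-{[(triethylsilyl)oxy]methyl}oxiran-2-yl]-3-methylhexa-2,4-dien-1-yl acetate | OC[C@]1([C@H](/C=C(C)/C=C/CO[Si](C(C)(C)C)(c2ccccc2)c2ccccc2)OC(C)=O)O[C@@H]1CO[Si](CC)(CC)CC | intermediate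
16 | (1S,2E,4E)-6-[(tert-butyldiphenylsilyl)oxy]-1-[(2R,3R)-2-formyl-3-{[(triethylsilyl)oxy]methyl}oxiran-2-yl]-3-methylhexa-2,4-dien-1-yl acetate | O=C[C@]1([C@H](/C=C(C)/C=C/CO[Si](C(C)(C)C)(c2ccccc2)c2ccccc2)OC(C)=O)O[C@@H]1CO[Si](CC)(CC)CC | intermediate
17 | vinylmagnesium bromide | C=C[Mg]Br | starting material
18 | (1S,2E,4E)-6-[(tert-butyldiphenylsilyl)oxy]-1-[(2R,3R)-2-(1-hydroxyprop-2-en-1-yl)-3-{[(triethylsilyl)oxy]methyl}oxiran-2-yl]-3-methylhexa-2,4-dien-1-yl acetate (C3 epimers) | C=CC(O)[C@]1([C@H](/C=C(C)/C=C/CO[Si](C(C)(C)C)(c2ccccc2)c2ccccc2)OC(C)=O)O[C@@H]1CO[Si](CC)(CC)CC | intermediate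
19 | (1S,2E,4E)-6-[(tert-butyldiphenylsilyl)oxy]-3-methyl-1-[(2R,3R)-2-{1-[(triethylsilyl)oxy]prop-2-en-1-yl}-3-{[(triethylsilyl)oxy]methyl}oxiran-2-yl]hexa-2,4-dien-1-yl acetate (C3 epimers) | C=CC(O[Si](CC)(CC)CC)[C@]1([C@H](/C=C(C)/C=C/CO[Si](C(C)(C)C)(c2ccccc2)c2ccccc2)OC(C)=O)O[C@@H]1CO[Si](CC)(CC)CC | intermediate
20 | (1S,2E,4E)-6-[(tert-butyldiphenylsilyl)oxy]-1-[(2R,3S)-3-formyl-2-{1-[(triethylsilyl)oxy]prop-2-en-1-yl}oxiran-2-yl]-3-methylhexa-2,4-dien-1-yl acetate (C3 epimers) | C=CC(O[Si](CC)(CC)CC)[C@]1([C@H](/C=C(C)/C=C/CO[Si](C(C)(C)C)(c2ccccc2)c2ccccc2)OC(C)=O)O[C@@H]1C=O | intermediate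
21 | 2-bromoprop-2-en-1-ol | OCC(Br)=C | starting material
22 | (1S,2E,4E)-6-[(tert-butyldiphenylsilyl)oxy]-1-[(2R,3R)-3-[1-hydroxy-2-(hydroxymethyl)prop-2-en-1-yl]-2-{1-[(triethylsilyl)oxy]prop-2-en-1-yl}oxiran-2-yl]-3-methylhexa-2,4-dien-1-yl acetate (C3 and C6 epimers) | C=CC(O[Si](CC)(CC)CC)[C@]1([C@H](/C=C(C)/C=C/CO[Si](C(C)(C)C)(c2ccccc2)c2ccccc2)OC(C)=O)O[C@@H]1C(O)C(=C)CO | intermediate
23 | (1S,2E,4E)-1-[(2R,3R)-3-{2-[(acetyloxy)methyl]-1-hydroxyprop-2-en-1-yl}-2-{1-[(triethylsilyl)oxy]prop-2-en-1-yl}oxiran-2-yl]-6-[(tert-butyldiphenylsilyl)oxy]-3-methylhexa-2,4-dien-1-yl acetate (C3 and C6 epimers; metathesis precursor) | C=CC(O[Si](CC)(CC)CC)[C@]1([C@H](/C=C(C)/C=C/CO[Si](C(C)(C)C)(c2ccccc2)c2ccccc2)OC(C)=O)O[C@@H]1C(O)C(=C)COC(C)=O | intermediate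
24 | [(1R,6R)-1-{(1S,2E,4E)-1-(acetyloxy)-6-[(tert-butyldiphenylsilyl)oxy]-3-methylhexa-2,4-dien-1-yl}-5-hydroxy-2-[(triethylsilyl)oxy]-7-oxabicyclo[4.1.0]hept-3-en-4-yl]methyl acetate (epimers at C2 and C5 of the bicycle; metathesis product) | CC(=O)OCC1=CC(O[Si](CC)(CC)CC)[C@]2([C@H](/C=C(C)/C=C/CO[Si](C(C)(C)C)(c3ccccc3)c3ccccc3)OC(C)=O)O[C@@H]2C1O | intermediate
25 | [(1R,6R)-1-[(1S,2E,4E)-1-(acetyloxy)-6-hydroxy-3-methylhexa-2,4-dien-1-yl]-2,5-dihydroxy-7-oxabicyclo[4.1.0]hept-3-en-4-yl]methyl acetate (epimers at C2 and C5 of the bicycle) | CC(=O)OCC1=CC(O)[C@]2([C@H](/C=C(C)/C=C/CO)OC(C)=O)O[C@@H]2C1O | intermediate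
26 | [(1R,6S)-1-[(1S,2E,4E)-1-(acetyloxy)-3-methyl-6-oxohexa-2,4-dien-1-yl]-2,5-dioxo-7-oxabicyclo[4.1.0]hept-3-en-4-yl]methyl acetate | CC(=O)OCC1=CC(=O)[C@]2([C@H](/C=C(C)/C=C/C=O)OC(C)=O)O[C@@H]2C1=O | target

Total step count: 19. Longest linear sequence: 17 steps (steps 1–3, then 6–19).

Steps most likely to fail

Step 17. The ring closure may be misdirected: the alkylidene formed at C2 can also cyclise onto the trisubstituted C8=C9 alkene (five-membered ring, chain expelled), and this could outpace capture of the hindered C1 methylene, or the catalyst may decay before the slow closure is complete. The fallback sets out from 23 and masks the competing diene. Liquid SO2 (hydroquinone, sealed tube, rt to 50 °C) should add cheletropically across C8–C11 to give the cis-2,5-disubstituted 3-sulfolene adduct of 23 F1. Metathesis of F1 with second-generation Grubbs catalyst, now without a reactive chain alkene, should give the cyclohexene sulfolene F2. Thermal extrusion of SO2 (toluene, NaHCO3, about 100 °C) returns the (E,E)-diene stereospecifically and rejoins the route at 24.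

Step 7. Oxygen transfer may lose chemoselectivity: the titanium-bound peroxide may attack the second allylic alkene C8=C9 within the (7R)-enantiomer, or over-oxidise 12, so that the resolution delivers little product. The fallback sets out from 9 and sets the epoxide before the diene is present. Tin–lithium exchange and trapping with paraformaldehyde gives (2,2-dimethyl-4,7-dihydro-1,3-dioxepin-5-yl)methanol F3. Catalytic Sharpless epoxidation of this primary allylic alcohol with D-(−)-diisopropyl tartrate gives [(1S,7R)-4,4-dimethyl-3,5,8-trioxabicyclo[5.1.0]octan-1-yl]methanol F4, with the epoxide configured as in 12. Dess–Martin oxidation gives the non-enolisable (1S,7R)-4,4-dimethyl-3,5,8-trioxabicyclo[5.1.0]octane-1-carbaldehyde F5. Addition of dienyllithium 5 (from 4) gives 12 together with its C7 epimer, the threo epoxy alcohol F6, and the two are separated. Compound 12 rejoins the route at step 8, and F6 is acetylated (Ac2O, pyridine, DMAP) to 13, so both epimers converge.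

Step 8. Direct displacement at the hindered C7 may be slow, so that elimination or attack of acetate at the diene terminus (allylic transposition) competes with clean inversion. The fallback sets out from 12 and replaces the redox condensation by a two-step sulfonate displacement. Chloromethanesulfonyl chloride and pyridine (0 °C) give the erythro chloromethanesulfonate of 12 F7. Caesium acetate with 18-crown-6 in toluene (about 60 °C) then displaces the sulfonate by SN2 with inversion and rejoins the route at 13.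

Further compounds
F1 | step 17 | sulfolene adduct of 23: (1R,...)-1-[(2S,3R)-oxiranyl]-substituted acetate in which C8–C11 form a cis-2,5-disubstituted 3-methyl-2,5-dihydrothiophene 1,1-dioxide (both facial isomers) | C=CC(O[Si](CC)(CC)CC)[C@]1([C@H](C2C(C)=CC(CO[Si](C(C)(C)C)(c3ccccc3)c3ccccc3)S2(=O)=O)OC(C)=O)O[C@@H]1C(O)C(=C)COC(C)=O
F2 | step 17 | sulfolene adduct of 24: cyclohexene with C8–C11 as the cis-2,5-disubstituted 3-methyl-2,5-dihydrothiophene 1,1-dioxide | CC(=O)OCC1=CC(O[Si](CC)(CC)CC)[C@]2([C@H](C3C(C)=CC(CO[Si](C(C)(C)C)(c4ccccc4)c4ccccc4)S3(=O)=O)OC(C)=O)O[C@@H]2C1O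
F3 | step 7 | (2,2-dimethyl-4,7-dihydro-1,3-dioxepin-5-yl)methanol | CC1(C)OCC=C(CO)CO1
F4 | step 7 | [(1S,7R)-4,4-dimethyl-3,5,8-trioxabicyclo[5.1.0]octan-1-yl]methanol | CC1(C)OC[C@]2(CO)O[C@@H]2CO1
F5 | step 7 | (1S,7R)-4,4-dimethyl-3,5,8-trioxabicyclo[5.1.0]octane-1-carbaldehyde | CC1(C)OC[C@]2(C=O)O[C@@H]2CO1
F6 | step 7 | (1S,2E,4E)-6-[(tert-butyldiphenylsilyl)oxy]-1-[(1R,7R)-4,4-dimethyl-3,5,8-trioxabicyclo[5.1.0]octan-1-yl]-3-methylhexa-2,4-dien-1-ol (threo; C7 epimer of 12) | CC1(C)OC[C@]2([C@H](/C=C(C)/C=C/CO[Si](C(C)(C)C)(c3ccccc3)c3ccccc3)O)O[C@@H]2CO1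
F7 | step 8 | (1R,2E,4E)-6-[(tert-butyldiphenylsilyl)oxy]-1-[(1S,7R)-4,4-dimethyl-3,5,8-trioxabicyclo[5.1.0]octan-1-yl]-3-methylhexa-2,4-dien-1-yl chloromethanesulfonate | CC1(C)OC[C@]2([C@@H](/C=C(C)/C=C/CO[Si](C(C)(C)C)(c3ccccc3)c3ccccc3)OS(=O)(=O)CCl)O[C@@H]2CO1
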